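Late in a run I stop watching how fast c(starting complex) falls and read the last row, at 4.00 d: complex with one exchanged stands at 32% on Monday and 55% on Wednesday.

common to all: starting complex 0.014 M

| charge | incoming ligand | remark | time |
|---|---|---|---|
| Monday's | 0.93 equiv | run made earlier |  |
| Wednesday's | 2.2 equiv | run made earlier |  |
| oak | 0.800 equiv |  | 4.0 d |
| elm | 1.20 equiv |  | 4.0 d |
| alder | 2.00 equiv |  | 4.0 d |

| run | time / d | complex with one exchanged / % | complex with three exchanged / % | starting complex / % |
|---|---|---|---|---|
| Monday's | 0.833 | 15 | 0 | 54 |
| Monday's | 1.67 | 18 | 0 | 40 |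
| Monday's | 2.50 | 23 | 2 | 35 |
| Monday's | 3.00 | 31 | 0 | 33 |
| Monday's | 4.00 | 32 | 3 | 29 |
| Wednesday's | 0.833 | 26 | 0 | 43 |
| Wednesday's | 1.67 | 41 | 1 | 27 |
| Wednesday's | 2.50 | 49 | 1 | 20 |
| Wednesday's | 3.00 | 49 | 1 | 19 |
| Wednesday's | 4.00 | 55 | 0 | 17 |

(readings scatter by 2 percentage points)

- what was read earlier has a scatter of 2 percentage points, one standard deviation

* final complex with one exchanged, as a percentage of the starting complex charged, for each flask in turn (oak, elm, alder)

I count halvings: how many times the part of the charge not yet complex with one exchanged has halved by that row. Monday gives 0.556 and Wednesday 1.15. The halvings won per equivalent of incoming ligand, at that time and with 0.014 M of starting complex charged, are then 0.469, a reading that carries the scatter. Laid along that line from Monday, my count gives 29.1% for oak, 37.7% for elm and 52.0% for alder.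

The forecast, from “A power-law or hyperbolic interpolation through these two points”, says 29%, 38% and 52%.

The flasks give 29.1% in oak, 39.4% in elm and 54.0% in alder, within the tolerance of the forecast.

    starting complex + incoming ligand ⇌ leaving ligand + complex with one exchanged (K = 7.00, k = 0.0129 M⁻¹ min⁻¹)
    complex with one exchanged + incoming ligand ⇌ leaving ligand + complex with two exchanged (K = 40.9, k = 5.38 × 10⁻⁴ M⁻¹ min⁻¹)
    complex with two exchanged + incoming ligand ⇌ leaving ligand + complex with three exchanged (K = 0.699, k = 0.0602 M⁻¹ min⁻¹)
    leaving ligand + complex with three exchanged → side product (k = 0.0173 M⁻¹ min⁻¹)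
    starting complex ⇌ dormant form (K = 1.10, k = 5.13 × 10⁻⁴ min⁻¹)

Elm's 39.4% counts as 0.723 halvings; adding 0.469 per equivalent up to alder's charge gives 53.3%, and alder holds 54.0%. In elm the forward step alone from complex with one exchanged to complex with two exchanged, with the other concentrations as charged, has a half-life of 53 d, longer than the 4.0 d of the run, so the run spans 0.0755 of that half-life. Complex with two exchanged stands in elm at 0.498% after 4.00 d.

The numbers in the tables are calculated for an exercise.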